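## Structural features

Uliginosin B (12, C28H34O8) is an achiral dimeric acylphloroglucinol built from three rings. Ring A is an enolised 2-acylcyclohexane-1,3,5-trione (isobutyrylfilicinic acid): C1 carries the isobutyryl group, C2 and C4 are enolic C–OH carbons, C3 carries the bridge, C5 is the quaternary gem-dimethyl carbon and C6 is the ring ketone. A single CH2 joins C3 of ring A to C1' of ring B, an aromatic isobutyrylphloroglucinol with free hydroxyls on C2' and C6' and the isobutyryl group on C5'. A 2,2-dimethyl-2H-pyran (ring C) is fused across C3'–C4', so the pyran oxygen sits on C4', next to the acyl carbon and para to the bridge. There are no stereocentres (C5 of ring A and C2 of the pyran each carry two identical methyl groups), so every selectivity question is one of regiochemistry or chemoselectivity. The fragile parts are the acidic, chelating β-triketone of ring A (which can condense with primary amines), the electron-rich 2H-chromene (acid, oxidants, light), the air-sensitive polyphenol, and the CH2 bridge, which hot base can cleave by retro-Michael loss of the ring A anion and rejoin in scrambled form. The real difficulty is to join two different but nearly identical nuclei through one carbon without homo-coupling, to put the gem-dimethyl group on only one of them, and to fuse ring C on O4' and not on O2'. The plan exploits the fact that ring A has the carbon and oxygen skeleton of ring B: without ring C and the two methyl groups on C5 (the carbon between the C4 enol and the C6 ketone), both halves are the same isobutyrylphloroglucinol, each with one unsubstituted ring carbon.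

## Logic of the disconnections

12 ⇒ 9 + 10. The two bonds of ring C that lie outside ring B are cut: O4'–CMe2 and C3'–CH. Ring C is the most sensitive part of 12 and all five of its non-aromatic carbons are present in 10, so it is best added last and in one operation. The cut removes a ring and leaves 9, which has a single unsubstituted sp2 carbon (C3'), so the site of C–C bond formation is fixed. The forward step must close on O4' and not on O2', and it must neither fragment the bridge nor derivatise the trione of ring A.

9 ⇒ 6 + two 7. Both C5–CH3 bonds of ring A are cut, so each molecule of 9 takes up two molecules of 7. Without the two methyl groups ring A is an aromatic trihydroxyphenyl ketone identical with ring B, so the unsymmetrical 9 becomes the symmetric 6 and no cross-coupling of two different halves is needed. The forward step pays for this: it must methylate one ring only, at carbon, and twice at the free carbon and not at the bridge-bearing one. 6 is deliberately left unprotected, because the phenolates are the nucleophiles and any group that told the rings apart would itself have to be introduced statistically. Control is sought through a deficit of 7, recycling of 6 and low temperature.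

6 ⇒ two 3 + 4. Both aryl–CH2 bonds are cut. The two aryl partners are identical, so the union needs no cross-selectivity and the whole dimer comes from one ketone and a one-carbon electrophile. The forward step must stop at the dimer, since 3 and 6 both keep free ring carbons. This calls for half an equivalent of 4, low temperature and a short reaction time.

3 ⇒ 1 + 2. The aryl–C(=O) bond is cut, which leads back to two commercial compounds. The forward acylation must give mono C-acylation and not O-acylation or double acylation.

## Other disconnections considered

Alternative 1: The cut is through the C6–C1 and C2–C3 bonds of ring A, so that C3–C6 (with the gem-dimethyl carbon and the bridge) come from a cyclobutenone and C1–C2 from an alkyne. In the forward key step, 3-ethoxy-4,4-dimethyl-2-[2,4,6-tris(methoxymethoxy)benzyl]cyclobut-2-en-1-one A2 would be heated with ethoxyacetylene A3. A 4π ring opening, a ketene–alkyne [2+2] addition of A3, a second 4π opening and a 6π electrocyclisation would lead to the dienone 3,5-diethoxy-6,6-dimethyl-4-[2,4,6-tris(methoxymethoxy)benzyl]cyclohexa-2,4-dien-1-one A1, which cannot become a phenol because C5 is quaternary.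
- In its favour: every substituent of ring A is placed by connectivity, the gem-dimethyl carbon is present from the start, and there is neither a statistical ring count nor a risk of over-alkylation. On regiocontrol in ring A it is better than the chosen plan.
- Against it: A2 needs its own multi-step preparation. The 6π closure must engage a fully substituted diene terminus, and the ketene stage of the cascade may be diverted into dimerisation. After A1 the route must still acylate C1 with 2, hydrolyse two vinylogous ester ethers, remove three MOM groups with acid next to the benzylic trione linkage, and acylate ring B with 2 before it reaches 9.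
- Comparison: both plans pass through 9 and share step 4, so on the pyran regiochemistry they are equal. Mechanistically the pericyclic cascade is more predictable in regiochemistry than a polar alkylation, but less tolerant of crowding. In step economy it would need roughly three times the four steps of the chosen plan.

Alternative 2: The cut is at the C3'–CH bond of ring C (chromene C4a–C4), with the O–CMe2 bond carried in as an aryl 1,1-dimethylpropargyl ether. In the forward key step, the para ether A5 (isobutyrylfilicinic acid carrying a 2,6-dihydroxy-4-(2-methylbut-3-yn-2-yloxy)benzyl group on C3) would be heated. A propargyl Claisen [3,3] shift to an ortho carbon, enolisation, a 1,5-hydrogen shift and oxa-6π closure would give A4, which is 12 without the isobutyryl group of ring B.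
- In its favour: the ether oxygen is the one para to the bridge and the two ortho carbons are equivalent, so only one chromene can form and its oxygen is where 12 needs it. On ring C regiochemistry it is better than step 4, which must choose between two hydroxyl groups.
- Against it: A4 lacks the acyl group of ring B. That group would have to be introduced last with 2, by Friedel–Crafts or Fries chemistry at the only free aromatic carbon, in the presence of an acid-sensitive 2H-chromene, free hydroxyls and the enolised trione, which is hard to defend under mild conditions. A5 itself would require selective O-alkylation of one hydroxyl beside the more acidic ring A enols, and its two different halves would first have to be joined by a cross-coupling.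
- Comparison: on ring A it is equal (the same kind of methylation, on a monomer). On pyran regiochemistry it is better. On the functional-group tolerance of its end-game and on step count (at least six or seven steps) it is worse.

Alternative 3: The cut is at the C4–C5 bond of ring A, so the quaternary carbon starts as an isopropyl methine of a diisobutyrylmethane unit and C4 as a lactone carbonyl. In the forward key step, Mg(OMe)2 A8 would open the lactone of 4-hydroxy-5-isobutyryl-6-isopropyl-3-[2,4,6-tris(benzyloxy)benzyl]-2H-pyran-2-one A7 by methanolysis. Dieckmann-type attack of an isopropyl methine carbanion on the freed ester carbon would then close ring A and give A6, isobutyrylfilicinic acid with the 2,4,6-tris(benzyloxy)benzyl group on C3. Either isobutyryl group may cyclise, since both outcomes are the same compound.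
- In its favour: the gem-dimethyl group is never installed by alkylation, so over-methylation, O-methylation and the choice between two rings do not arise. On the integrity of ring A it is better than the chosen plan.
- Against it: a quaternary centre would have to form through a tertiary, singly activated carbanion in a substrate whose more acidic sites are already enolates, which is kinetically demanding. A7 must be assembled from three components. Afterwards three benzyl ethers must be hydrogenolysed and ring B acylated with 2 under Lewis acid, which may scramble the bridge, before 9 is reached.
- Comparison: from 9 onward it is equal, since step 4 is the same. Mechanistically its ring closure is certain in regiochemistry but doubtful in rate, whereas the chosen alkylation is certain in rate but statistical in selectivity. In step economy it is about twice as long.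

Key step: step 3

Remark: the enolised trione ring is drawn throughout in the 2,4-dien-1-one tautomer of the target; other enol forms are the same compound.
Remark: every partner that contributes non-hydrogen atoms (2, 4, 7, 10) is entered as a numbered reactant. Step 3 incorporates two molecules of 7, one for each new C5–CH3 bond: the first stands as the numbered reactant and the second is entered under the reagents that add atoms. No other reagent leaves atoms in a product.

## Steps

Step 1
Reactants: 1 phloroglucinol; 2 isobutyryl chloride
Product: 3 isobutyrylphloroglucinol, 2-methyl-1-(2,4,6-trihydroxyphenyl)propan-1-one
Conditions: 2 (1.05 equiv), AlCl3 (3.5 equiv), PhNO2, 0 °C → 65 °C; then ice/aq. HCl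
Reagents that add atoms: none
Why: Friedel–Crafts C-acylation of the highly activated triol; any aryl ester formed first should undergo Fries rearrangement under AlCl3, and the ketone–AlCl3 complex deactivates the ring towards a second acylation.

Step 2
Reactants: 3 isobutyrylphloroglucinol (2 equiv); 4 formaldehyde
Product: 6 methylenebis(isobutyrylphloroglucinol), the symmetric homodimer, via hydroxymethyl ketone 5 (not isolated)
Conditions: 37% aq. CH2O (0.5 equiv), 1% aq. KOH, 0–5 °C, 5–10 min; then dil. HCl
Reagents that add atoms: none
Why: Phenolate hydroxymethylation (Lederer–Manasse) gives 5, which loses water to an ortho-quinone methide that a second phenolate of 3 traps by Michael addition. Both partners are the same, so only one dimer can form, and the half equivalent of 4 with short contact at 0 °C limits chain growth.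

Step 3
Reactants: 6 methylenebis(isobutyrylphloroglucinol); 7 methyl iodide (2 equiv incorporated per molecule of 9)
Product: 9 isobutyrylfilicinic acid bridged through CH2 to isobutyrylphloroglucinol (12 without ring C), via C-monomethyl homodimer 8 (not isolated)
Conditions: NaOMe (5 equiv), MeI (7, 1.3 equiv in total, added slowly), MeOH, 0 °C → rt; then aq. HCl; recovered 6 recycled
Reagents that add atoms: methyl iodide (the second molecule of 7, which supplies the second C5 methyl group), CI
Why: Methoxide converts 6 into its ring phenolates (the hydroxyl para to each acyl group is the most acidic), and the one ring carbon that still carries hydrogen attacks a first molecule of 7 in an SN2 step; tautomerisation gives the C-methyl phenol 8. The more electron-rich phenolate of 8 takes up a second molecule of 7 at the same carbon, giving a 4,4-dimethylcyclohexadienone that cannot rearomatise and rests as the enolised β-triketone of ring A, so two molecules of 7 and two of NaOMe are consumed for each molecule of 9. The closest known reaction type is the NaOMe/MeI dearomative gem-dimethylation of monomeric acylphloroglucinols to acylfilicinic acids. No ring is closed and no stereocentre is created, because C5 receives two identical methyl groups. The step needs methylation of one ring only: this is set statistically by charging less of 7 than even one ring per dimer would consume and recycling 6, and it is helped because the once-methylated ring of 8 is more nucleophilic than an untouched ring, so the second methyl group should go to the same ring. It needs C- and not O-methylation, which the hydrogen-bonding methanol medium and the soft electrophile favour, and attack at the free carbon and not the bridge-bearing one, which the arylmethyl group shields. Ring A of 9 is a delocalised triketonate whose only remaining nucleophilic carbon (C3) is blocked by the bridge, while methylation of ring B of 9 is held back only by the shortage of 7. Low temperature should keep retro-Michael scrambling of the CH2 bridge slow.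

Step 4
Reactants: 9 the des-pyran dimer; 10 prenal (3-methylbut-2-enal)
Product: 12 uliginosin B, via ring B ortho-quinone methide 11 (not isolated)
Conditions: 10 (2 equiv), ethylenediammonium diacetate (20 mol %), toluene, 100 °C
Reagents that add atoms: none
Why: Amine-catalysed Knoevenagel-type condensation of the iminium ion of 10 at C3', the only free carbon of 9, followed by loss of the amine, gives the 1-oxatriene 11, which closes ring C by oxa-6π electrocyclisation (formal [3+3] chromene annulation); no stereocentre is formed. Closure on O4' is expected because the C2' and C6' hydroxyls are held in the hydrogen-bond network with ring A (C6'–OH also with the acyl group), which leaves O4' free to become the oxatriene carbonyl; ring A has no free carbon and stays a spectator.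

## Compound list

1 | phloroglucinol (benzene-1,3,5-triol) | Oc1cc(O)cc(O)c1 | starting material
2 | isobutyryl chloride (2-methylpropanoyl chloride) | CC(C)C(Cl)=O | starting material
3 | isobutyrylphloroglucinol, 2-methyl-1-(2,4,6-trihydroxyphenyl)propan-1-one | CC(C)C(=O)c1c(O)cc(O)cc1O | intermediate
4 | formaldehyde | C=O | starting material
5 | 1-[2,4,6-trihydroxy-3-(hydroxymethyl)phenyl]-2-methylpropan-1-one (formed in the flask, not isolated) | CC(C)C(=O)c1c(O)cc(O)c(CO)c1O | intermediate
6 | methylenebis(isobutyrylphloroglucinol), 1,1'-[methylenebis(2,4,6-trihydroxybenzene-3,1-diyl)]bis(2-methylpropan-1-one) | CC(C)C(=O)c1c(O)cc(O)c(Cc2c(O)cc(O)c(C(=O)C(C)C)c2O)c1O | intermediate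
7 | methyl iodide | CI | starting material
8 | homodimer 6 with one methyl group on the free carbon of one ring (formed in the flask, not isolated) | CC(C)C(=O)c1c(O)c(C)c(O)c(Cc2c(O)cc(O)c(C(=O)C(C)C)c2O)c1O | intermediate
9 | 3,5-dihydroxy-6,6-dimethyl-2-(2-methylpropanoyl)-4-{[2,4,6-trihydroxy-3-(2-methylpropanoyl)phenyl]methyl}cyclohexa-2,4-dien-1-one | CC(C)C(=O)C1=C(O)C(Cc2c(O)cc(O)c(C(=O)C(C)C)c2O)=C(O)C(C)(C)C1=O | intermediate
10 | prenal (3-methylbut-2-enal) | CC(C)=CC=O | starting material
11 | ring B ortho-quinone methide of 9: (Z)-3-methylbut-2-enylidene on C3' with the vinyl group syn to the C4' carbonyl, C2' and C6' hydroxyls retained (formed in the flask, not isolated) | CC(C)C(=O)C1=C(O)C(CC2=C(O)/C(=C/C=C(C)C)C(=O)C(C(=O)C(C)C)=C2O)=C(O)C(C)(C)C1=O | intermediate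
12 | uliginosin B, 3,5-dihydroxy-4-{[5,7-dihydroxy-2,2-dimethyl-8-(2-methylpropanoyl)-2H-chromen-6-yl]methyl}-6,6-dimethyl-2-(2-methylpropanoyl)cyclohexa-2,4-dien-1-one | CC(C)C(=O)C1=C(O)C(Cc2c(O)c3c(c(C(=O)C(C)C)c2O)OC(C)(C)C=C3)=C(O)C(C)(C)C1=O | target

Total step count: 4. Longest linear sequence: 4 steps (1 → 3 → 6 → 9 → 12).

## Least certain steps

Step 3 (key step). The most likely failure is loss of ring discrimination: the second ring may be methylated about as fast as the first, so the deficit of 7 would give only a statistical distribution. Further risks are methylation at the bridge-bearing carbon or on oxygen, and methoxide-induced retro-Michael cleavage and recombination of the bridge. The cause is that both rings are the same phenolate nucleophile and the product can expel the stabilised ring A anion. The fallback gives up the desymmetrisation and sets out from 3. Monomer 3 is gem-dimethylated with NaOMe and 7 in MeOH to isobutyrylfilicinic acid F1. F1 is aminomethylated at its single free carbon with dimethylmethyleneiminium iodide to the Mannich base 3-[(dimethylamino)methyl]isobutyrylfilicinic acid F2. Warming F2 with an excess of 3 in dioxane at about 80 °C should join the two halves by elimination–addition: loss of dimethylamine, then conjugate addition of a free carbon of 3 to the exposed CH2 electrophile. The route is rejoined at 9. Cross-selectivity is imposed by attaching the one-carbon unit beforehand to the partner that has only one free carbon.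

Step 4. The most likely failure is closure of the oxatriene on the wrong oxygen (O2' in place of O4'), since both hydroxyls flank C3'. Two further risks are thermal retro-Michael scrambling of the bridge at 100 °C and capture of the primary amine catalyst by the ring A triketone as a vinylogous amide. The fallback moves the annulation to the monomer and sets out from 3 and 10. The same amine-catalysed annulation on 3 should give 8-isobutyryl-5,7-dihydroxy-2,2-dimethyl-2H-chromene F3, and regiochemical purity is secured by chromatography at this simple stage. F3 has one free aromatic carbon (C6). Heating it with the Mannich base F2 (made from 3 as in the fallback to step 3) should forge the CH2 bridge with loss of dimethylamine. The route is rejoined at 12, and the pyran regiochemistry is then fixed before the dimer exists.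

Step 2. The most likely failure is over-condensation: 3 and 6 both keep free nucleophilic carbons, so chain growth past the dimer and double hydroxymethylation compete once free formaldehyde is present. The fallback replaces the one-pot condensation by a stepwise one and sets out from 3. Mono-aminomethylation of 3 with one equivalent of dimethylmethyleneiminium iodide gives the Mannich base 3-[(dimethylamino)methyl]isobutyrylphloroglucinol F4. Heating F4 with an excess of 3 should expel dimethylamine and join the two rings by elimination–addition. The route is rejoined at 6, and no free formaldehyde is present to attack the dimer.

## Further compounds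

F1 | step 3 | isobutyrylfilicinic acid, 3,5-dihydroxy-6,6-dimethyl-2-(2-methylpropanoyl)cyclohexa-2,4-dien-1-one | CC(C)C(=O)C1=C(O)C=C(O)C(C)(C)C1=O
F2 | step 3 | 4-[(dimethylamino)methyl]-3,5-dihydroxy-6,6-dimethyl-2-(2-methylpropanoyl)cyclohexa-2,4-dien-1-one (Mannich base of F1) | CC(C)C(=O)C1=C(O)C(CN(C)C)=C(O)C(C)(C)C1=O
F3 | step 4 | 8-isobutyryl-5,7-dihydroxy-2,2-dimethyl-2H-chromene, 1-(5,7-dihydroxy-2,2-dimethyl-2H-chromen-8-yl)-2-methylpropan-1-one | CC(C)C(=O)c1c(O)cc(O)c2C=CC(C)(C)Oc12
F4 | step 2 | 1-{3-[(dimethylamino)methyl]-2,4,6-trihydroxyphenyl}-2-methylpropan-1-one (Mannich base of 3) | CC(C)C(=O)c1c(O)cc(O)c(CN(C)C)c1O
A1 | alternative 1 | 3,5-diethoxy-6,6-dimethyl-4-[2,4,6-tris(methoxymethoxy)benzyl]cyclohexa-2,4-dien-1-one | CCOC1=CC(=O)C(C)(C)C(OCC)=C1Cc1c(OCOC)cc(OCOC)cc1OCOC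
A2 | alternative 1 | 3-ethoxy-4,4-dimethyl-2-[2,4,6-tris(methoxymethoxy)benzyl]cyclobut-2-en-1-one | CCOC1=C(Cc2c(OCOC)cc(OCOC)cc2OCOC)C(=O)C1(C)C
A3 | alternative 1 | ethoxyacetylene (ethoxyethyne) | CCOC#C
A4 | alternative 2 | uliginosin B lacking the isobutyryl group of ring B | CC(C)C(=O)C1=C(O)C(Cc2c(O)c3C=CC(C)(C)Oc3cc2O)=C(O)C(C)(C)C1=O
A5 | alternative 2 | isobutyrylfilicinic acid carrying a 2,6-dihydroxy-4-(2-methylbut-3-yn-2-yloxy)benzyl group on C3 | CC(C)C(=O)C1=C(O)C(Cc2c(O)cc(OC(C)(C)C#C)cc2O)=C(O)C(C)(C)C1=O
A6 | alternative 3 | isobutyrylfilicinic acid carrying a 2,4,6-tris(benzyloxy)benzyl group on C3 | CC(C)C(=O)C1=C(O)C(Cc2c(OCc3ccccc3)cc(OCc3ccccc3)cc2OCc2ccccc2)=C(O)C(C)(C)C1=O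
A7 | alternative 3 | 4-hydroxy-5-(2-methylpropanoyl)-6-(propan-2-yl)-3-[2,4,6-tris(benzyloxy)benzyl]-2H-pyran-2-one | CC(C)C(=O)C1=C(C(C)C)OC(=O)C(Cc2c(OCc3ccccc3)cc(OCc3ccccc3)cc2OCc2ccccc2)=C1O
A8 | alternative 3 | magnesium dimethoxide, Mg(OMe)2 | [Mg+2].[O-]C.[O-]C
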